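(The data come from a simulation with made-up constants; noise was put on by code.)

Take Tuesday's run at its last reading and count as D whatever is neither J nor G.

the same everywhere: E 1.99 M

| flask | D | remark | time |
|---|---|---|---|
| Tuesday's | 2.7 M | run made earlier |  |
| flask | 1.9 M |  | 8.0 h |

Tuesday's run (percent of the D charged)

| time / h | J / % | G / % |
|---|---|---|
| 1.00 | 11.9 | 21.7 |
| 2.00 | 22.5 | 22.9 |
| 3.00 | 27.7 | 22.9 |
| 4.00 | 29.2 | 23.1 |
| 5.00 | 29.5 | 24.0 |
| 6.00 | 27.5 | 24.0 |

(scatter of a reading: 0.5 percentage points)

- the analysis behind the earlier runs scatters by 0.5 percentage points, standard deviation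

- amount of J in the flask at 8.0 h, in percent of the D charged
- amount of G in the flask at 8.0 h, in percent of the D charged
- amount of D in the flask at 8.0 h, in percent of the D charged

That count gave Tuesday's run a ratio r of 0.495, the holding ratio, G over D in one flask, which is a pre-equilibrium constant if it stays put; it is a reading and carries the scatter. Between 5.00 h and 6.00 h the J reading of Tuesday's run went from 29.5% to 27.5%. I carried that slide on to 8.0 h and got 23.5% J, assuming that percentages carry over to the smaller charge of D. Splitting the rest of the charge by r gave me 51.2% D and 25.3% G. The forecast differed from my reckoning: it said 43% J, 28% G and 29% D, holding that “the same E still limits”. The new flask gave 25.8% J, 25.3% G and 48.9% D.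

    D ⇌ G (K = 0.500, k = 0.0120 min⁻¹)
    E → Q (k = 0.00750 min⁻¹)
    G + Q ⇌ J (K = 12.0 M⁻¹, k = 0.110 M⁻¹ min⁻¹)
    2 Q → X (k = 0.0970 M⁻¹ min⁻¹)

In the new flask J slid because it fell back to G + Q while Q was lost to X: against 25.8% there, J stood at 69.8% with the step to X taken away and at 63.0% with the falling back taken away. By their own step alone, both ways together, D and G relaxed with a half-life of 0.321 h, shorter than the 8.0 h of the new flask. Split by r, the rest beside the new flask's J made 49.6% D. The same flask left for 80.0 h had J down to 3.45%, which r split into 64.6% D, and it held 64.4% D.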